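**Retrosynthetic overview**

1. Locants follow the 2-oxaspiro[4.5]decane core: ring B (lactone) = C1(H)(side chain), O2, C3(=O), C4H2, C5 (spiro); ring A = C5, C6(=O), C7=C8, C9(OAc), C10. Endgame: side-chain terminus by cross metathesis, C9–OAc by ketoreductase reduction of a C6,C9-enedione, C7=C8 by Saegusa–Ito oxidation, C3=O by oxidation of a lactol.
2. Key disconnection C3–C4: a formate-level Prins cyclisation of an exocyclic C5=C4 alkene onto an O2-bound carbenium ion C3 closes a six-membered oxane (O2, C3, C4, C5, C6, C1); a pinacol shift of C1 from C6 to C5 then contracts it to ring B and creates the spiro centre C5 and the C6 ketone in the same operation.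
3. Enabling feature: C5 bears the C4 methylene, the O2-bearing C1 and the C6 carbonyl of ring A, so ring B is a 3-acyl oxolane whose acyl group lies in ring A; returning C1 to C6 uncovers a plain allylic 1,2-diol, a 1-(1-hydroxyalkyl)-2-methylidenecyclohexanol.
4. The diol comes from a hydroxyl-directed singlet-oxygen ene reaction of a bis-allylic alcohol, made by asymmetric alkenylzinc addition of (E)-1-iodo-2-methylpenta-1,4-diene to an enal derived from Hagemann's ester, whose ring, ester carbon and methyl group become C5–C10, C1 and C4.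
5. Ring order: ring A is bought; the transient oxane and then ring B form in the key step; stereochemistry is relayed C1 (catalyst) → C6 (ene reaction) → C5 (1,2-shift) → C9 (enzyme).

Key step: step 8

Remark: the C3 acetal centre is carried as an anomeric mixture because it ends as the lactone carbonyl; the C5 descriptor changes (5S in 17–20, 5R from 21 on) only through CIP priorities, the geometry being unchanged.

**Step 1**
Reactants: 1 Hagemann's ester (ethyl 2-methyl-4-oxocyclohex-2-ene-1-carboxylate, racemic)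
Product: 2 ethyl 7-methyl-1,4-dioxaspiro[4.5]dec-7-ene-8-carboxylate
Conditions: ethylene glycol (3 equiv), p-TsOH·H2O (cat.), benzene, reflux, Dean–Stark
Reagents that add atoms: ethylene glycol, OCCO
Why: Acid-catalysed ketalisation of the enone proceeds through the dienol ether and leaves the alkene in the tetrasubstituted position conjugated with the ester (deconjugative ketalisation), which also removes the racemic stereocentre of 1.

**Step 2**
Reactants: 2 ethyl 7-methyl-1,4-dioxaspiro[4.5]dec-7-ene-8-carboxylate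
Product: 3 (7-methyl-1,4-dioxaspiro[4.5]dec-7-en-8-yl)methanol
Conditions: DIBAL-H (iBu2AlH, 2.2 equiv), CH2Cl2, −78 → 0 °C; aq. Rochelle salt
Reagents that add atoms: none
Why: DIBAL-H 1,2-reduction of the enoate stops at the allylic alcohol and leaves the ketal untouched.

**Step 3**
Reactants: 3 (7-methyl-1,4-dioxaspiro[4.5]dec-7-en-8-yl)methanol
Product: 4 7-methyl-1,4-dioxaspiro[4.5]dec-7-ene-8-carbaldehyde
Conditions: MnO2 (excess), CH2Cl2, rt
Reagents that add atoms: none
Why: MnO2 oxidises the allylic alcohol selectively to the enal without over-oxidation (allylic alcohol oxidation).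

**Step 4**
Reactants: 5 pent-1-en-4-yne
Product: 7 (1E)-1-iodo-2-methylpenta-1,4-diene, via alkenylalane 6 (not isolated)
Conditions: Me3Al (2 equiv), Cp2ZrCl2 (0.2 equiv), CH2Cl2, 0 °C → rt; then I2, THF, −30 → 0 °C
Reagents that add atoms: trimethylaluminium, C[Al](C)C; iodine, II
Why: Negishi zirconium-catalysed syn-carboalumination puts methyl on the internal and aluminium on the terminal alkyne carbon, and iodinolysis with retention gives the (E)-vinyl iodide, the monosubstituted alkene being far less reactive.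

**Step 5**
Reactants: 4 7-methyl-1,4-dioxaspiro[4.5]dec-7-ene-8-carbaldehyde; 7 (1E)-1-iodo-2-methylpenta-1,4-diene
Product: 10 (1R,2E)-3-methyl-1-(7-methyl-1,4-dioxaspiro[4.5]dec-7-en-8-yl)hexa-2,5-dien-1-ol, via alkenyllithium 8 (not isolated), via dialkenylzinc 9 (not isolated)
Conditions: 7 (2.4 equiv), t-BuLi (4.8 equiv), Et2O, −78 °C; ZnBr2 (1.2 equiv), −78 → 0 °C; TEEDA, hexanes; (+)-MIB (10 mol %), then 4, −10 °C; aq. NH4Cl
Reagents that add atoms: none
Why: Iodine–lithium exchange with retention of alkene geometry and transmetalation give an alkenylzinc that adds 1,2 to the enal under amino-alcohol catalysis (catalytic asymmetric organozinc addition); (+)-MIB, the antipode of the Si-face-selective (−)-MIB, directs Re-face attack and sets C1 as (R).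

**Step 6**
Reactants: 10 (1R,2E)-3-methyl-1-(7-methyl-1,4-dioxaspiro[4.5]dec-7-en-8-yl)hexa-2,5-dien-1-ol
Product: 12 (1R,2E)-1-[(8R)-8-hydroxy-7-methylidene-1,4-dioxaspiro[4.5]decan-8-yl]-3-methylhexa-2,5-dien-1-ol, via tertiary hydroperoxide 11 (not isolated)
Conditions: O2, visible light, tetraphenylporphyrin (cat.), CH2Cl2, −20 °C; then PPh3 (1.1 equiv), −20 °C → rt
Reagents that add atoms: dioxygen, O=O
Why: In this hydroxyl-directed Schenck ene reaction the A(1,3)-minimised conformer (carbinol H in the alkene plane) lets the OH hydrogen-bond singlet oxygen onto its own face of the more electron-rich tetrasubstituted alkene, so oxygen bonds to the carbinol-bearing alkene carbon and a hydrogen leaves the cis methyl group, giving the threo hydroperoxide with the exocyclic methylene and an (R) tertiary carbinol, after which PPh3 reduces the O–O bond.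

**Step 7**
Reactants: 12 (1R,2E)-1-[(8R)-8-hydroxy-7-methylidene-1,4-dioxaspiro[4.5]decan-8-yl]-3-methylhexa-2,5-dien-1-ol
Product: 13 (1R,2E)-3-methyl-1-[(8R)-7-methylidene-8-(trimethylsilyloxy)-1,4-dioxaspiro[4.5]decan-8-yl]-1-(trimethylsilyloxy)hexa-2,5-diene
Conditions: 1-(trimethylsilyl)imidazole (3 equiv), CH2Cl2, rt
Reagents that add atoms: 1-(trimethylsilyl)imidazole, C[Si](C)(C)n1ccnc1
Why: The N-silylimidazole silylates both the secondary and the hindered tertiary hydroxyl under neutral conditions, which spares the acid-sensitive allylic diol.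

**Step 8**
Reactants: 13 (1R,2E)-3-methyl-1-[(8R)-7-methylidene-8-(trimethylsilyloxy)-1,4-dioxaspiro[4.5]decan-8-yl]-1-(trimethylsilyloxy)hexa-2,5-diene; 14 trimethyl orthoformate
Product: 17 (1R,5S)-9,9-(ethylenedioxy)-3-methoxy-1-[(1E)-2-methylpenta-1,4-dien-1-yl]-2-oxaspiro[4.5]decan-6-one (C3 anomers), via mixed orthoformate 15 (not isolated), via isochromenylium cation 16 (not isolated)
Conditions: 14 (3 equiv), TMSOTf (0.3 equiv), 2,6-di-tert-butyl-4-methylpyridine (0.4 equiv), CH2Cl2, −78 → −40 °C; Et3N, aq. NaHCO3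
Reagents that add atoms: none
Why: Proposed new method: TMSOTf ionises the orthoformate, the secondary silyl ether at C1 exchanges onto the dimethoxycarbenium ion to give 15, and loss of methoxide leaves an O2-bound methoxycarbenium ion at C3 that is attacked by the terminal carbon C4 of the exocyclic 1,1-disubstituted alkene, forming the C3–C4 bond and the tertiary C5 cation 16, whereupon the C6–C1 bond shifts to C5 while the C6 silyl ether collapses to the ketone and returns the silyl cation to the catalytic cycle. The closest known reaction type is the Prins cyclisation–pinacol rearrangement of allylic 1,2-diol acetals to 3-acyl tetrahydrofurans, run here with an orthoester-derived (formate-level) carbenium ion instead of an aldehyde-derived one, so that C3 emerges as the acetal of the lactone. The oxane closes by 6-endo-trig attack of the alkene on the carbenium ion through a chair, and ring B then arises by ring contraction through a suprafacial 1,2-alkyl shift; ring A is not changed. C5 is set by chirality transfer from C6, because C1 migrates with retention onto the face of C5 over which it already sits, and the chair with the dienyl group on C1 and C7 both equatorial places that group cis to the C6 carbonyl; C3 forms as an inconsequential anomeric mixture. The step needs Markovnikov attack through C4 (secured by the tertiary cation and the six-membered chair), migration of C1 and not C7 (only the C6–C1 bond is parallel to the empty orbital at C5) and reaction at the exocyclic alkene only (the side-chain alkenes cannot reach C3 through an unstrained ring).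

**Step 9**
Reactants: 17 (1R,5S)-9,9-(ethylenedioxy)-3-methoxy-1-[(1E)-2-methylpenta-1,4-dien-1-yl]-2-oxaspiro[4.5]decan-6-one
Product: 19 (1R,5S)-9,9-(ethylenedioxy)-3-methoxy-1-[(1E)-2-methylpenta-1,4-dien-1-yl]-2-oxaspiro[4.5]dec-7-en-6-one, via silyl enol ether 18 (not isolated)
Conditions: LDA, TMSCl, THF, −78 °C; then Pd(OAc)2 (1.1 equiv), MeCN, rt
Reagents that add atoms: none
Why: In this Saegusa–Ito oxidation the ketone can enolise only towards C7 (C5 is quaternary), so a single silyl enol ether forms and Pd(OAc)2 converts it into the C7=C8 enone by β-hydride elimination.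

**Step 10**
Reactants: 19 (1R,5S)-9,9-(ethylenedioxy)-3-methoxy-1-[(1E)-2-methylpenta-1,4-dien-1-yl]-2-oxaspiro[4.5]dec-7-en-6-one
Product: 20 (1R,5S)-3-hydroxy-1-[(1E)-2-methylpenta-1,4-dien-1-yl]-2-oxaspiro[4.5]dec-7-ene-6,9-dione (C3 anomers)
Conditions: 1 M aq. HCl, THF, 0 °C → rt
Reagents that add atoms: water, O
Why: Aqueous acid hydrolyses both the dioxolane and the methyl acetal, and the quaternary C5 prevents aromatisation or epimerisation of the resulting enedione.

**Step 11**
Reactants: 20 (1R,5S)-3-hydroxy-1-[(1E)-2-methylpenta-1,4-dien-1-yl]-2-oxaspiro[4.5]dec-7-ene-6,9-dione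
Product: 21 (1R,5R)-1-[(1E)-2-methylpenta-1,4-dien-1-yl]-2-oxaspiro[4.5]dec-7-ene-3,6,9-trione
Conditions: TEMPO (0.2 equiv), PhI(OAc)2 (1.5 equiv), CH2Cl2, rt
Reagents that add atoms: none
Why: Oxoammonium (TEMPO/PhI(OAc)2) oxidation converts the lactol into the γ-lactone chemoselectively under non-basic conditions, which avoids retro-aldol opening and leaves the alkenes and the enedione alone.

**Step 12**
Reactants: 21 (1R,5R)-1-[(1E)-2-methylpenta-1,4-dien-1-yl]-2-oxaspiro[4.5]dec-7-ene-3,6,9-trione
Product: 22 (1R,5R,9S)-9-hydroxy-1-[(1E)-2-methylpenta-1,4-dien-1-yl]-2-oxaspiro[4.5]dec-7-ene-3,6-dione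
Conditions: NADPH-dependent ketoreductase (Re-face selective at C9, chosen from a panel), NADP+ (cat.), propan-2-ol, phosphate buffer pH 7.0, DMSO (10 vol %), 30 °C
Reagents that add atoms: none
Why: A ketoreductase should reduce the less hindered C9 carbonyl (flanked by CH2 and CH) and not C6 (next to the quaternary C5), as in biocatalytic reductions of 2,2-disubstituted cyclohexene-1,4-diones, and an enzyme delivering hydride to the Re face (the face cis to C4) sets C9 as (S) with the hydroxyl cis to C1.

**Step 13**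
Reactants: 22 (1R,5R,9S)-9-hydroxy-1-[(1E)-2-methylpenta-1,4-dien-1-yl]-2-oxaspiro[4.5]dec-7-ene-3,6-dione
Product: 23 (1R,5R,9S)-1-[(1E)-2-methylpenta-1,4-dien-1-yl]-3,6-dioxo-2-oxaspiro[4.5]dec-7-en-9-yl acetate
Conditions: Ac2O, pyridine, DMAP (cat.), CH2Cl2, 0 °C
Reagents that add atoms: acetic anhydride, CC(=O)OC(C)=O
Why: DMAP-catalysed acylation of the secondary allylic alcohol proceeds with retention, and no acidic hydrogen is available for elimination of the acetate.

**Step 14**
Reactants: 23 (1R,5R,9S)-1-[(1E)-2-methylpenta-1,4-dien-1-yl]-3,6-dioxo-2-oxaspiro[4.5]dec-7-en-9-yl acetate; 24 2-methylbut-3-en-2-ol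
Product: 25 (1R,5R,9S)-1-[(1E,4E)-6-hydroxy-2,6-dimethylhepta-1,4-dien-1-yl]-3,6-dioxo-2-oxaspiro[4.5]dec-7-en-9-yl acetate, the target
Conditions: 24 (10 equiv), second-generation Hoveyda–Grubbs catalyst (5 mol %), CH2Cl2, 40 °C
Reagents that add atoms: none
Why: Olefin cross metathesis of the monosubstituted alkene with an excess of the slowly homodimerising tertiary allylic alcohol should give the (E)-disubstituted alkene, while the trisubstituted alkene and the electron-poor ring alkene stay inert.

**Compound list**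

1 | Hagemann's ester, ethyl 2-methyl-4-oxocyclohex-2-ene-1-carboxylate (racemic) | CCOC(=O)C1CCC(=O)C=C1C | starting material
2 | ethyl 7-methyl-1,4-dioxaspiro[4.5]dec-7-ene-8-carboxylate | CCOC(=O)C1=C(C)CC2(CC1)OCCO2 | intermediate
3 | (7-methyl-1,4-dioxaspiro[4.5]dec-7-en-8-yl)methanol | OCC1=C(C)CC2(CC1)OCCO2 | intermediate
4 | 7-methyl-1,4-dioxaspiro[4.5]dec-7-ene-8-carbaldehyde | O=CC1=C(C)CC2(CC1)OCCO2 | intermediate
5 | pent-1-en-4-yne | C#CCC=C | starting material
6 | dimethyl[(1E)-2-methylpenta-1,4-dien-1-yl]alane | C[Al](C)/C=C(\C)CC=C | intermediate (not isolated)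
7 | (1E)-1-iodo-2-methylpenta-1,4-diene | I/C=C(\C)CC=C | intermediate
8 | [(1E)-2-methylpenta-1,4-dien-1-yl]lithium | [Li]/C=C(\C)CC=C | intermediate (not isolated)
9 | bis[(1E)-2-methylpenta-1,4-dien-1-yl]zinc | [Zn](/C=C(\C)CC=C)/C=C(\C)CC=C | intermediate (not isolated)
10 | (1R,2E)-3-methyl-1-(7-methyl-1,4-dioxaspiro[4.5]dec-7-en-8-yl)hexa-2,5-dien-1-ol | O[C@H](/C=C(\C)CC=C)C1=C(C)CC2(CC1)OCCO2 | intermediate
11 | (1R,2E)-1-[(8R)-8-hydroperoxy-7-methylidene-1,4-dioxaspiro[4.5]decan-8-yl]-3-methylhexa-2,5-dien-1-ol | O[C@H](/C=C(\C)CC=C)[C@@]1(OO)CCC2(OCCO2)CC1=C | intermediate (not isolated)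
12 | (1R,2E)-1-[(8R)-8-hydroxy-7-methylidene-1,4-dioxaspiro[4.5]decan-8-yl]-3-methylhexa-2,5-dien-1-ol | O[C@H](/C=C(\C)CC=C)[C@@]1(O)CCC2(OCCO2)CC1=C | intermediate
13 | (1R,2E)-3-methyl-1-[(8R)-7-methylidene-8-(trimethylsilyloxy)-1,4-dioxaspiro[4.5]decan-8-yl]-1-(trimethylsilyloxy)hexa-2,5-diene | C[Si](C)(C)O[C@H](/C=C(\C)CC=C)[C@@]1(O[Si](C)(C)C)CCC2(OCCO2)CC1=C | intermediate
14 | trimethyl orthoformate | COC(OC)OC | starting material
15 | mixed orthoformate: 13 with the secondary silyl group replaced by dimethoxymethyl | COC(OC)O[C@H](/C=C(\C)CC=C)[C@@]1(O[Si](C)(C)C)CCC2(OCCO2)CC1=C | intermediate (not isolated)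
16 | 6,6-(ethylenedioxy)-3-methoxy-1-[(1E)-2-methylpenta-1,4-dien-1-yl]-8a-(trimethylsilyloxy)octahydro-1H-isochromen-4a-ylium, (1R,8aR) | COC1C[C+]2CC3(OCCO3)CC[C@]2(O[Si](C)(C)C)[C@@H](/C=C(\C)CC=C)O1 | intermediate (not isolated)
17 | (1R,5S)-9,9-(ethylenedioxy)-3-methoxy-1-[(1E)-2-methylpenta-1,4-dien-1-yl]-2-oxaspiro[4.5]decan-6-one (C3 anomers) | O=C1CCC2(OCCO2)C[C@]13CC(OC)O[C@@H]3/C=C(\C)CC=C | intermediate
18 | 6-(trimethylsilyloxy)-6-ene silyl enol ether of 17, (1R,5S) | C[Si](C)(C)OC1=CCC2(OCCO2)C[C@]13CC(OC)O[C@@H]3/C=C(\C)CC=C | intermediate (not isolated)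
19 | (1R,5S)-9,9-(ethylenedioxy)-3-methoxy-1-[(1E)-2-methylpenta-1,4-dien-1-yl]-2-oxaspiro[4.5]dec-7-en-6-one | O=C1C=CC2(OCCO2)C[C@]13CC(OC)O[C@@H]3/C=C(\C)CC=C | intermediate
20 | (1R,5S)-3-hydroxy-1-[(1E)-2-methylpenta-1,4-dien-1-yl]-2-oxaspiro[4.5]dec-7-ene-6,9-dione (C3 anomers) | O=C1C=CC(=O)C[C@]12CC(O)O[C@@H]2/C=C(\C)CC=C | intermediate
21 | (1R,5R)-1-[(1E)-2-methylpenta-1,4-dien-1-yl]-2-oxaspiro[4.5]dec-7-ene-3,6,9-trione | O=C1C=CC(=O)C[C@]12CC(=O)O[C@@H]2/C=C(\C)CC=C | intermediate
22 | (1R,5R,9S)-9-hydroxy-1-[(1E)-2-methylpenta-1,4-dien-1-yl]-2-oxaspiro[4.5]dec-7-ene-3,6-dione | O[C@@H]1C=CC(=O)[C@@]2(CC(=O)O[C@@H]2/C=C(\C)CC=C)C1 | intermediate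
23 | (1R,5R,9S)-1-[(1E)-2-methylpenta-1,4-dien-1-yl]-3,6-dioxo-2-oxaspiro[4.5]dec-7-en-9-yl acetate | CC(=O)O[C@@H]1C=CC(=O)[C@@]2(CC(=O)O[C@@H]2/C=C(\C)CC=C)C1 | intermediate
24 | 2-methylbut-3-en-2-ol | C=CC(C)(C)O | starting material
25 | (+)-miliusane XVII, (1R,5R,9S)-1-[(1E,4E)-6-hydroxy-2,6-dimethylhepta-1,4-dien-1-yl]-3,6-dioxo-2-oxaspiro[4.5]dec-7-en-9-yl acetate | CC(=O)O[C@@H]1C=CC(=O)[C@@]2(CC(=O)O[C@@H]2/C=C(\C)C/C=C/C(C)(C)O)C1 | target

**Step count and risks**

Total steps: 14. Longest linear sequence: 13 (steps 1–3 and 5–14, from Hagemann's ester).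

Steps most likely to fail:

1. Step 8 (proposed new method). The alkoxy-stabilised carbenium ion may be too weak an electrophile, so that ionisation of the tertiary allylic silyl ether or of the allylic C1–O bond, or proton loss from the C5 cation, outruns C3–C4 bond formation; a boat transition state would erode the C1/C5 relationship. The fallback uses known chemistry and sets out from diol 12. Acetal exchange with methyl 2,2-dimethoxyacetate (CSA, benzene, 60 °C) gives the glyoxylate acetal F1. SnCl4 (CH2Cl2, −78 → −20 °C) then effects the established aldehyde-acetal Prins cyclisation–pinacol rearrangement, which forms the same C3–C4 bond and gives the spiro keto ester F2. LiOH (THF/H2O) gives the acid F3, and Hofer–Moest anodic decarboxylation in methanol (graphite anode, NaOMe cat.) replaces the carboxyl group by methoxy. The fallback comes back to the route at 17.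

2. Step 6. The ene reaction may also occur at the side-chain trisubstituted alkene, hydrogen may be abstracted from ring CH2 to give endocyclic alkenes, or the hydrogen-bond control of the face may weaken. The fallback sets out from 10. Buffered mCPBA (NaHCO3, CH2Cl2, 0 °C) performs a hydroxyl-directed, A(1,3)-controlled threo epoxidation of the tetrasubstituted alkene to the epoxy alcohol F4. Et2Al(TMP), made from LiTMP and Et2AlCl (toluene, 0 °C), then isomerises the epoxide by syn-elimination of a methyl hydrogen to the exocyclic allylic alcohol. The fallback comes back at 12.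

3. Step 12. No enzyme of the panel may accept the spiro enedione with the needed regio- and facial selectivity, or conjugate reduction of the enedione may compete in the buffer. The fallback sets out from 21 and uses substrate control: Luche reduction (NaBH4, CeCl3·7H2O, MeOH, −78 °C) should reduce the less hindered C9 carbonyl in 1,2 fashion. The (9S)-alcohol so formed is 22, where the fallback comes back to the route. Any (9R)-epimer, the epi-alcohol F5, is converted by Mitsunobu reaction with acetic acid (PPh3, DIAD, THF, 0 °C), with inversion at C9, directly into 23.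

**Further compounds**

F1 | step 8 | methyl glyoxylate acetal of diol 12 (2-methoxycarbonyl-1,3-dioxolane across the C1 and C6 oxygens, acetal epimers) | COC(=O)C1O[C@H](/C=C(\C)CC=C)[C@@]2(O1)CCC3(OCCO3)CC2=C
F2 | step 8 | methyl (1R,5S)-9,9-(ethylenedioxy)-1-[(1E)-2-methylpenta-1,4-dien-1-yl]-6-oxo-2-oxaspiro[4.5]decane-3-carboxylate (C3 epimers) | O=C1CCC2(OCCO2)C[C@]13CC(C(=O)OC)O[C@@H]3/C=C(\C)CC=C
F3 | step 8 | (1R,5S)-9,9-(ethylenedioxy)-1-[(1E)-2-methylpenta-1,4-dien-1-yl]-6-oxo-2-oxaspiro[4.5]decane-3-carboxylic acid (C3 epimers) | O=C1CCC2(OCCO2)C[C@]13CC(C(=O)O)O[C@@H]3/C=C(\C)CC=C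
F4 | step 6 | (1R,2E)-3-methyl-1-[(1'S,6'S)-1'-methylspiro[1,3-dioxolane-2,3'-[7]oxabicyclo[4.1.0]heptan]-6'-yl]hexa-2,5-dien-1-ol | O[C@H](/C=C(\C)CC=C)[C@@]12CCC3(OCCO3)C[C@]1(C)O2
F5 | step 12 | (1R,5R,9R)-9-hydroxy-1-[(1E)-2-methylpenta-1,4-dien-1-yl]-2-oxaspiro[4.5]dec-7-ene-3,6-dione | O[C@H]1C=CC(=O)[C@@]2(CC(=O)O[C@@H]2/C=C(\C)CC=C)C1
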